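To whoever takes the bench from me: the flask to watch is dusk, where substrate goes evenly into coupling partner over 2.50 d.

| flask | substrate | coupling partner | remark | time |
|---|---|---|---|---|
| north | 0.25 M | 0.275 M | run made earlier |  |
| south-west | 0.35 M | 0.275 M | run made earlier |  |
| north-west | 0.55 M | 0.275 M | run made earlier |  |
| midnight | 0.25 M | 0.275 M (fed, over 2.50 d) | a stirred flask in which coupling partner is dosed at a steady rate over 2.50 d without added volume, worked up at 2.5 d | 2.5 d |
| dusk | 0.25 M (fed, over 2.50 d) | 0.275 M | all but substrate at the start; substrate goes in evenly over 2.50 d, the run ends at 2.5 d | 2.5 d |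
| noon | 0.25 M | 0.275 M | one stirred flow tank at steady state, fed with the mixture as stated, mean residence time 2.5 d |  |
| winter | 0.25 M | 0.275 M | a closed flask charged with all of it at once and left for 2.5 d | 2.5 d |

- north (time / h: target / %, substrate / %): 5.00: 24.5, 20.2; 10.0: 25.5, 8.4; 15.0: 23.0, 4.0; 20.0: 19.3, 2.3; 25.0: 16.6, 1.3; 30.0: 13.3, 0.7; 40.0: 9.4, 0.5
- south-west (time / d: target / %, substrate / %): 0.417: 21.8, 6.8; 0.833: 16.1, 2.0; 1.25: 10.8, 0.8; 1.67: 7.4, 0.7; 2.00: 5.1, 0.1; 2.50: 3.2, 0.3; 3.00: 2.0, 0
- north-west (time / d: target / %, substrate / %): 0.417: 16.9, 4.8; 0.833: 11.8, 1.5; 1.25: 7.9, 0.7; 1.67: 5.3, 0; 2.00: 3.9, 0; 2.50: 2.6, 0; 3.00: 1.7, 0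

(scatter of a reading: 0.3 percentage points)

- the set-up with the highest amount of target at the outlet or at the end, in percent of the substrate put in ("none" if the first two lie within 2 percentage points) (midnight / dusk / noon / winter / none)
- amount of target at the outlet or at the end, in percent of the substrate put in, midnight
- amount of target at the outlet or at the end, in percent of the substrate put in, dusk
- amount of target at the outlet or at the end, in percent of the substrate put in, noon
- amount of target at the outlet or at the end, in percent of the substrate put in, winter

- the stated concentrations are those of everything mixed, before any reaction; amounts are the same in each set-up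
- the feed brings no volume worth counting
- the earlier runs were made in a closed, stirred flask

Here is the reckoning I trust. In the north run substrate falls from 8.4 % to 4.0 % between 10.0 h and 15.0 h, a first-order 3.56 d⁻¹, which I read as the pseudo-first-order pull of coupling partner. At 5.00 h it already stands at 20.2 %. A first-order loss plus a second-order self-loss fits both stretches with a crossover level of 0.0965 M: the [substrate] at which the two losses run equally fast, so that coupling's share at any moment is the crossover divided by crossover plus [substrate].

Winter starts with a share of 27.8 %. In dusk the feed of 0.100 M d⁻¹ balances the two losses near 0.0227 M, below the crossover, so the share is 80.9 %, drifting down as partner is used. Leave the feed alone.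

The forecast reasons: “So substrate also destroys itself, second order.” It names dusk, with dusk 23 % (19 % to 27 %), noon 16 %, winter 4.5 %, midnight 3.1 %.

The flask gives dusk: 21.7 %, against noon 16.1 %, winter 4.18 %, midnight 2.72 %. Beside dusk's target stand 42.8 % of isomer of the product, and the relaxation half-life of that pair, 0.554 d, is short against the 2.5 d. Dusk's substrate peaks at 0.0288 M, above my balance and below the crossover. But the crossover comes from the north run, and at the end of dusk 41.4 % of the coupling partner's charge stands, so I hold the share of 80.9 % to the early feed and give none for the peak.

    target ⇌ isomer of the product (K = 29.0, k = 1.40 × 10⁻⁵ s⁻¹)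
    substrate + coupling partner → target, rate k2*[substrate]*[coupling partner]^0.5 (k = 7.40 × 10⁻⁵ M⁻⁰·⁵ s⁻¹)
    2 substrate → self-condensation product (k = 2.40 × 10⁻⁴ M⁻¹ s⁻¹)

Take dusk with 1.0 M of substrate: the balance gives 0.0665 M, a share of 59.2 %, which asks 0.592 M of partner against 0.275 M charged, so partner is the limiting reagent. Computed, 0 % of coupling partner remains and target is 5.40 %.

The runs stem from a simulated flask on assumed constants, noise included.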